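## The problem

CNP0348256.1 is a (3R)-isoflavanone: a chroman-4-one (ring C: O1, C2, C3, C4; ring A: C4a to C8a) with a 2,4-dihydroxy-5-geranylphenyl ring B at C3. Ring A is a C-methylphloroglucinol with hydroxyls at C5 and C7 and the methyl group at C6. The first difficulty is regiochemical: an acylated methylphloroglucinol has two ortho oxygens that can both become O1, so any route that closes ring C onto a preformed ring A must tell the 6-methyl from the 8-methyl pattern. The second is the single stereocentre C3, which is benzylic and alpha to the C4 ketone. No other stereocentre exists to control it, and it enolises in acid or base, so it has to be set by a reagent late and then handled gently. The geranyl chain excludes hydrogenolysis and hydroboration, and its trisubstituted alkene next to the C4' hydroxyl can cyclise to a chroman in strong acid. The free tetraphenol is easily oxidised and ring A is nucleophilic at C8. The enabling feature is that ring A is an acylphloroglucinol. Carbons C4a to C8a are a folded triketide acylated at C4a by C4, and the C8a oxygen is the ether O1 bound to C2. An open chain with ketones at C4, C8a and C7, an ester at C5 and a hydroxyl at C2 therefore holds every atom of rings A and C.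

## Retrosynthesis

Geranyl stands for (2E)-3,7-dimethylocta-2,6-dien-1-yl throughout.

**C3–H bond, made last (24 from 23, 22, 21, 20).** Because C3 enolises so readily, it is formed as the final skeletal event. Target 24 comes from its tetrakis-silyl ether 23 by fluoride alone. Ketone 23 comes from the achiral enol silane 22 by catalytic enantioselective protonation, and 22 from the racemic persilylated ketone 21, itself made from racemic tetraphenol 20. Setting C3 earlier would oblige every later step to avoid acid and base. Setting it here reduces the problem to racemic 20 and asks the forward step only for facial selectivity at a tetrasubstituted enol silane. Silyl ethers are chosen for this stage so that nothing but buffered fluoride touches the molecule afterwards.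

**Ring B acetals (20 from 19).** The two MOM ethers that carry ring B through the organometallic chemistry are removed with acid while the material is still racemic, so acid-promoted enolisation of C3 costs nothing. The precursor 19 differs from 20 only in these two groups.

**O1–C8a and C4a–C5 (19 from 17 through 18).** This is the central cut. Both rings are opened to the hydroxy trioxo ester 17. In the forward sense the C2 hydroxyl adds to the C8a ketone and water is lost to give dihydropyranone 18, and C4a then attacks the C5 ester in a Claisen closure with aromatisation. Cutting only C4–C4a (acylation of a preformed phloroglucinol), only O1–C8a or only C2–C3 would each need a ring A building block with three differentiated oxygens and the methyl group correctly placed. Here ring A does not exist until O1 is already tied to C2, so the methyl group can only appear at C6. Precursor 17 is acyclic and carries one enolisable stereocentre. The forward reaction must fold the chain in the Claisen and not the aldol or lactone sense.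

**C4–C4a (17 from 16, from 15 and 11).** Silyl ether 16 is cut between the C4 carbonyl and C4a into trianion 15 of dioxo ester 14 and the ring B Weinreb amide 11. This divides the chain into two pieces of similar size at a bond that polyanion acylation makes directly. The silyl group on the C2 oxygen keeps the hydroxyl from quenching the polyanion or cyclising early. The forward step needs addition to the amide carbonyl to outrun deprotonation of its acidic alpha-position.

**C8–C8a (14 from 12 through 13).** Dioxo ester 14 is cut to the dianion 13 of commercial methyl 2-methylacetoacetate 12 and an acetyl Weinreb amide. The C6 methyl group of the target is thus bought with 12.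

**C2–C3 and C3–C1' (11 from 10, 9, 8, 7, 6).** The hydroxymethyl carbon C2 is removed as formaldehyde (aldol of amide enolate 9 from Weinreb amide 8, then silylation of 10). Amide 8 comes from ethyl arylacetate 7, which is cut at the aryl–CH2 bond to aryl bromide 6 and a Reformatsky reagent. Each step is a standard enolate reaction and the fragment shrinks to a simple aryl bromide.

**Geranyl–C5' (6 from 2 and 3, 2 from 1).** The geranyl–aryl bond is cut to geranyl bromide 3 and the dibromide 2, the bis-MOM ether of 4,6-dibromoresorcinol 1. The two equivalent bromines mark C5' and C1', so the substitution pattern of ring B is fixed by the starting material. The forward step passes through aryllithium 4 and arylcopper 5 and must exchange only one bromine.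

## Roads not taken

**Alternative 1:** Ring C is cut at C4–C4a and O1–C2, leading to the symmetric phenol 3,5-bis(methoxymethoxy)-4-methylphenol A2 and the ring B enal 2-[5-bromo-2,4-bis(methoxymethoxy)phenyl]prop-2-enal A3. With PhB(OH)2 and propionic acid the two would condense to a vinyl ortho-quinone methide that closes by oxa-electrocyclisation to the isoflav-3-ene A1.
- Merits: this road is more convergent than the chosen one. It joins two aromatic blocks in one step, needs no polyanion chemistry, and fixes the ring A pattern just as securely, because both ortho positions of A2 are equivalent.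
- Weak points: A1 has the wrong oxidation level. The C3=C4 alkene must be hydroborated and the carbinol oxidised. Hydroboration cannot be done with the geranyl chain present, which is why A1 carries bromine, and the later bromine–lithium exchange cannot be done once the ketone is present, so these operations must be interleaved with protection. Enals of type A3, unsubstituted at the beta-carbon, polymerise readily, and the annulation is best established for beta,beta-disubstituted enals. Four MOM ethers must survive hot carboxylic acid. The stereocentre still needs a separate late solution.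
- Comparison: the chosen plan is less convergent, but ring C is delivered at the ketone oxidation level with the geranyl chain already attached, so nothing stands between ring formation and the stereo-setting endgame.

**Alternative 2:** Only C2–C3 is cut. The diazo ketone A5, 2-diazo-1-[2,4-bis(tert-butyldimethylsilyloxy)-6-methoxy-3-methylphenyl]-2-[2,4-bis(tert-butyldimethylsilyloxy)-5-geranylphenyl]ethanone, would lose nitrogen on Rh2(S-PTTL)4 or its antipode. The C3 carbene would insert into a C–H bond of the C8a methoxy group to give A4, the tetrakis-silyl ether of the (R)-target, which is the same compound as 23.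
- Merits: in step economy and directness of stereocontrol this road is better than the chosen one. Ring closure and the stereocentre come from one catalytic event and the product is one fluoride step from the target.
- Weak points: the insertion must take place into a primary C–H bond and form a six-membered ring, the least favourable case even with oxygen activation. The methoxy oxygen and the ortho silyloxy oxygen of ring B are both placed to attack the carbene and form five-membered oxonium ylides that rearrange. Enantiocontrol at the carbene carbon of such an aryl ketone carbene is unproven. Ring A of A5 needs one methyl ether and two silyl ethers placed correctly around the methyl group, so the 6- versus 8-methyl problem moves into the building block.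
- Comparison: the chosen plan is longer, but it has an enantioselective step of a type already shown on alpha-aryl cyclic ketone enol silanes and a ring A whose pattern follows from the chain.

**Alternative 3:** The ether bond O1–C8a is cut with C4 kept as a carbinol. The bromo diol A7, (1S,2R)-1-[6-bromo-2,4-bis(methoxymethoxy)-3-methylphenyl]-2-[5-geranyl-2,4-bis(methoxymethoxy)phenyl]propane-1,3-diol, would close under CuI, 1,10-phenanthroline and Cs2CO3 to the trans-(3R,4S)-isoflavan-4-ol A6.
- Merits: C3 can be set early by reliable asymmetric aldol chemistry and cannot enolise while C4 is a carbinol. In security of configuration over most of the route this road is better than the chosen one. The position of the bromine fixes the ring A pattern and copper-catalysed aryl etherification is well known.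
- Weak points: after ring closure the carbinol must be oxidised and four MOM ethers removed with acid from an enolisable alpha-aryl ketone carrying a geranyl chain, so the configuration is most exposed at the very end. The aryl bromide is electron-rich and ortho-substituted. Ring A of A7 requires a regiodefined pentasubstituted bromo aldehyde, and an auxiliary or catalyst sequence is added.
- Comparison: the chosen plan sets the stereocentre late, but after that point the molecule sees only buffered fluoride, and no pentasubstituted arene has to be prepared.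

Key step: step 10

Assumption: the (S)-catalyst is written in step 14 for definiteness; which antipode protonates the face leading to 3R must be settled on the first run, and the (R)-catalyst is used if the sense is opposite. Compounds 10, 11 and 16 to 21 are racemic, and 14, 16, 17 and 18 are drawn as keto forms although they should be largely enolised (17 partly as its cyclic hemiketal).

## Route

Step 1
Reactants: 1 4,6-dibromoresorcinol
Product: 2 1,5-dibromo-2,4-bis(methoxymethoxy)benzene
Conditions: MOMCl (2.6 equiv), i-Pr2NEt (3.5 equiv), CH2Cl2, 0 °C to rt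
Reagents that add atoms: chloromethyl methyl ether, COCCl
Why: O-alkylation of both phenols by the alpha-chloro ether under amine base; the MOM ethers tolerate the organometallic steps and stabilise the ortho-metalated arene by chelation.

Step 2
Reactants: 2 1,5-dibromo-2,4-bis(methoxymethoxy)benzene; 3 geranyl bromide
Product: 6 1-bromo-5-geranyl-2,4-bis(methoxymethoxy)benzene, via aryllithium 4 (not isolated), via arylcopper 5 (not isolated)
Conditions: n-BuLi (1.05 equiv), THF, −78 °C; CuBr·SMe2 (1.1 equiv), −78 to −40 °C; 3 (1.2 equiv), −40 to 0 °C
Reagents that add atoms: none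
Why: Bromine–lithium exchange should stop after one of the two equivalent bromines because the electron-rich aryllithium 4 resists a second exchange; transmetalation to the monovalent copper species 5 and allylic substitution at the primary carbon of 3 (the tertiary gamma-carbon is shielded) should give the linear arene with the E alkene intact.

Step 3
Reactants: 6 1-bromo-5-geranyl-2,4-bis(methoxymethoxy)benzene
Product: 7 ethyl 2-[5-geranyl-2,4-bis(methoxymethoxy)phenyl]acetate
Conditions: BrZnCH2CO2Et (0.5 M stock solution in THF, 2.0 equiv), Pd2(dba)3 (1.5 mol%), XPhos (6 mol%), THF, 60 °C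
Reagents that add atoms: (2-ethoxy-2-oxoethyl)zinc bromide, CCOC(=O)C[Zn]Br
Why: Negishi-type coupling of a Reformatsky reagent (palladium-catalysed alpha-arylation of a zinc ester enolate); the bulky biaryl phosphine allows oxidative addition of the electron-rich ortho-alkoxy aryl bromide to zerovalent palladium, and the weakly basic zinc enolate leaves the MOM ethers and the alkenes alone.

Step 4
Reactants: 7 ethyl 2-[5-geranyl-2,4-bis(methoxymethoxy)phenyl]acetate
Product: 8 2-[5-geranyl-2,4-bis(methoxymethoxy)phenyl]-N-methoxy-N-methylacetamide
Conditions: MeNHOMe·HCl (1.6 equiv), i-PrMgCl (3.2 equiv), THF, −20 to 0 °C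
Reagents that add atoms: N,O-dimethylhydroxylamine hydrochloride, CNOC.Cl
Why: Weinreb amide formation by aminolysis of the ester with the chloromagnesium amide of N,O-dimethylhydroxylamine; it is done before hydroxymethylation so that no beta-oxygenated ester meets the basic amide.

Step 5
Reactants: 8 2-[5-geranyl-2,4-bis(methoxymethoxy)phenyl]-N-methoxy-N-methylacetamide
Product: 10 rac-2-[5-geranyl-2,4-bis(methoxymethoxy)phenyl]-3-hydroxy-N-methoxy-N-methylpropanamide, via lithium amide enolate 9 (not isolated)
Conditions: LiN(i-Pr)2 (1.15 equiv), THF, −78 °C; CH2O (gas from cracked paraformaldehyde), −78 °C; aq. NH4Cl, −78 °C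
Reagents that add atoms: formaldehyde, C=O
Why: Aldol addition of the aryl-stabilised amide enolate 9 to monomeric formaldehyde (hydroxymethylation); the cold quench keeps the aldolate from beta-elimination, and the new centre (later C3) is racemic by design.

Step 6
Reactants: 10 rac-2-[5-geranyl-2,4-bis(methoxymethoxy)phenyl]-3-hydroxy-N-methoxy-N-methylpropanamide
Product: 11 rac-3-(tert-butyldimethylsilyloxy)-2-[5-geranyl-2,4-bis(methoxymethoxy)phenyl]-N-methoxy-N-methylpropanamide
Conditions: TBSCl (1.3 equiv), imidazole (2.5 equiv), CH2Cl2, 0 °C to rt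
Reagents that add atoms: tert-butyldimethylsilyl chloride, CC(C)(C)[Si](C)(C)Cl
Why: Standard silylation of a primary alcohol; the silyl ether keeps the hydroxyl from quenching the polyanion of step 8 and from attacking the chain carbonyls before the key step.

Step 7
Reactants: 12 methyl 2-methylacetoacetate
Product: 14 methyl 2-methyl-3,5-dioxohexanoate, via dilithium dianion 13 (not isolated)
Conditions: LiN(i-Pr)2 (2.2 equiv), THF, 0 °C; MeC(O)N(OMe)Me (0.9 equiv), −78 to 0 °C; 1 M HCl
Reagents that add atoms: N-methoxy-N-methylacetamide, CC(=O)N(C)OC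
Why: Gamma-acylation of a beta-keto ester dianion; the terminal carbanion of 13 is its most nucleophilic site, and the Weinreb amide gives a chelated adduct that collapses only on work-up, so the product is not acylated again.

Step 8
Reactants: 14 methyl 2-methyl-3,5-dioxohexanoate; 11 rac-3-(tert-butyldimethylsilyloxy)-2-[5-geranyl-2,4-bis(methoxymethoxy)phenyl]-N-methoxy-N-methylpropanamide
Product: 16 rac-methyl 9-(tert-butyldimethylsilyloxy)-8-[5-geranyl-2,4-bis(methoxymethoxy)phenyl]-2-methyl-3,5,7-trioxononanoate, via trilithium trianion 15 (not isolated)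
Conditions: 14 (2.5 equiv), LiN(i-Pr)2 (7.5 equiv), THF, −78 to 0 °C; 11 (1.0 equiv), −78 to −30 °C; aq. NH4Cl, −78 °C
Reagents that add atoms: none
Why: Terminal acylation of a 3,5-dioxo ester trianion by a Weinreb amide, the polyanion chain extension used for polyketide-type chains; the last-formed carbanion of 15 is the most nucleophilic, excess 15 at low temperature favours carbonyl addition over alpha-deprotonation of 11, and the chelated adduct persists until the cold quench.

Step 9
Reactants: 16 rac-methyl 9-(tert-butyldimethylsilyloxy)-8-[5-geranyl-2,4-bis(methoxymethoxy)phenyl]-2-methyl-3,5,7-trioxononanoate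
Product: 17 rac-methyl 8-[5-geranyl-2,4-bis(methoxymethoxy)phenyl]-9-hydroxy-2-methyl-3,5,7-trioxononanoate
Conditions: HF·pyridine, pyridine, THF, 0 °C
Reagents that add atoms: none
Why: Fluoride cleavage of the primary silyl ether in a pyridine-buffered medium that spares the aryl MOM ethers and the beta-hydroxy ketone; 17 is taken on without chromatography.

Step 10
Reactants: 17 rac-methyl 8-[5-geranyl-2,4-bis(methoxymethoxy)phenyl]-9-hydroxy-2-methyl-3,5,7-trioxononanoate
Product: 19 rac-3-[5-geranyl-2,4-bis(methoxymethoxy)phenyl]-5,7-dihydroxy-6-methylchroman-4-one, via dihydropyranone keto ester 18 (not isolated)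
Conditions: PPTS (0.2 equiv), 4 Å molecular sieves, CH2Cl2, rt to 40 °C; evaporate; Mg(OMe)2 (5 equiv), MeOH, rt to 60 °C; cold 1 M HCl to pH 4
Reagents that add atoms: none
Why: Proposed new method: PPTS should add the C2 hydroxyl to the C8a ketone and dehydrate the hemiketal to the vinylogous ester 18, after which Mg(OMe)2 removes a proton from the side-chain methylene (C8) to give a dienolate whose ring carbon C4a attacks the methyl ester, expels methoxide and leaves a cyclohexenedione that enolises twice to the aromatic 5,7-diol; the closest known reaction types are the acid cyclodehydration of delta-hydroxy beta-diketones to 2,3-dihydro-4H-pyran-4-ones and the Mg(OMe)2-mediated Claisen cyclisation of 3,5,7-triketo esters to acylphloroglucinols, which have not been run in sequence on one chain. Ring C closes by 6-exo-trig attack of oxygen on the C8a carbonyl, and ring A closes by 6-(enolexo)-exo-trig attack of C4a on the ester carbonyl. No stereocentre is created: C3 stays racemic and enolisable, and the methyl-bearing carbon of the chain becomes aromatic C6. The selectivity needed is Claisen folding in a single regiochemical sense, and it is secured because O1 is already bonded to C8a when ring A forms: the methyl group can then only end at C6, the C8a oxygen can no longer lactonise onto the ester, and the C4 carbonyl, now part of a vinylogous ester, is a poor aldol acceptor. Magnesium chelation of the beta-keto ester should hold the ester close to C4a and temper retro-Claisen cleavage by methoxide. Once ring A is aromatic it is a magnesium phenolate, which makes O1 a poor leaving group and should protect ring C against opening by beta-elimination.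

Step 11
Reactants: 19 rac-3-[5-geranyl-2,4-bis(methoxymethoxy)phenyl]-5,7-dihydroxy-6-methylchroman-4-one
Product: 20 rac-3-(5-geranyl-2,4-dihydroxyphenyl)-5,7-dihydroxy-6-methylchroman-4-one
Conditions: 3 M aq. HCl/MeOH (1:10), 45 °C
Reagents that add atoms: none
Why: Acid-catalysed acetal exchange of the two aryl MOM ethers with methanol, which traps the methoxymethyl cation as dimethoxymethane; it is run on racemic material so that acid enolisation at C3 is harmless, and these are the usual conditions for freeing prenylated and geranylated polyphenols.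

Step 12
Reactants: 20 rac-3-(5-geranyl-2,4-dihydroxyphenyl)-5,7-dihydroxy-6-methylchroman-4-one
Product: 21 rac-5,7-bis(tert-butyldimethylsilyloxy)-3-[2,4-bis(tert-butyldimethylsilyloxy)-5-geranylphenyl]-6-methylchroman-4-one
Conditions: TBSOTf (5 equiv), 2,6-lutidine (8 equiv), CH2Cl2, −78 to 0 °C
Reagents that add atoms: tert-butyldimethylsilyl triflate, CC(C)(C)[Si](C)(C)OS(=O)(=O)C(F)(F)F
Why: The silyl triflate with a hindered pyridine base should silylate all four phenols, including the hydrogen-bonded C5 hydroxyl and the hindered C2' hydroxyl, while 2,6-lutidine is too weak a base to turn the ketone into its enol silane at low temperature.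

Step 13
Reactants: 21 rac-5,7-bis(tert-butyldimethylsilyloxy)-3-[2,4-bis(tert-butyldimethylsilyloxy)-5-geranylphenyl]-6-methylchroman-4-one
Product: 22 5,7-bis(tert-butyldimethylsilyloxy)-3-[2,4-bis(tert-butyldimethylsilyloxy)-5-geranylphenyl]-6-methyl-4-(trimethylsilyloxy)-2H-chromene
Conditions: TMSOTf (1.5 equiv), Et3N (3 equiv), CH2Cl2, 0 °C to rt; pentane, filtration
Reagents that add atoms: trimethylsilyl triflate, C[Si](C)(C)OS(=O)(=O)C(F)(F)F
Why: Soft enolisation with silyl triflate and amine gives the only possible enol silane, since C3 carries the sole alpha-hydrogen; the stereocentre is erased on purpose and the product is isolated by non-aqueous work-up.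

Step 14
Reactants: 22 5,7-bis(tert-butyldimethylsilyloxy)-3-[2,4-bis(tert-butyldimethylsilyloxy)-5-geranylphenyl]-6-methyl-4-(trimethylsilyloxy)-2H-chromene
Product: 23 (3R)-5,7-bis(tert-butyldimethylsilyloxy)-3-[2,4-bis(tert-butyldimethylsilyloxy)-5-geranylphenyl]-6-methylchroman-4-one
Conditions: (S)-3,3'-bis(2,4,6-triisopropylphenyl)-BINOL N-triflyl thiophosphoramide (5 mol%), PhOH (1.1 equiv), toluene, −20 °C to rt
Reagents that add atoms: none
Why: Catalytic enantioselective protonation of the silyl enol ether of an alpha-aryl cyclic ketone by a chiral N-triflyl thiophosphoramide with phenol as stoichiometric proton source; the chiral acid protonates C3 from one face within a contact ion pair, which sets 3R, and phenol takes up the trimethylsilyl group and regenerates the acid.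

Step 15
Reactants: 23 (3R)-5,7-bis(tert-butyldimethylsilyloxy)-3-[2,4-bis(tert-butyldimethylsilyloxy)-5-geranylphenyl]-6-methylchroman-4-one
Product: 24 (3R)-3-(5-geranyl-2,4-dihydroxyphenyl)-5,7-dihydroxy-6-methylchroman-4-one (CNP0348256.1)
Conditions: HF·pyridine, pyridine, THF, 0 °C to rt
Reagents that add atoms: none
Why: Fluoride cleavage of the four aryl silyl ethers in a pyridine-buffered medium that should neither enolise the alpha-aryl ketone nor touch the geranyl chain, so the configuration set in step 14 is kept.

## Compound list

1 | 4,6-dibromoresorcinol (4,6-dibromobenzene-1,3-diol) | Oc1cc(O)c(Br)cc1Br | starting material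
2 | 1,5-dibromo-2,4-bis(methoxymethoxy)benzene | COCOc1cc(OCOC)c(Br)cc1Br | intermediate
3 | geranyl bromide, (2E)-1-bromo-3,7-dimethylocta-2,6-diene | CC(C)=CCC/C(C)=C/CBr | starting material
4 | [5-bromo-2,4-bis(methoxymethoxy)phenyl]lithium | COCOc1cc(OCOC)c(Br)cc1[Li] | intermediate
5 | [5-bromo-2,4-bis(methoxymethoxy)phenyl]copper | COCOc1cc(OCOC)c(Br)cc1[Cu] | intermediate
6 | 1-bromo-5-[(2E)-3,7-dimethylocta-2,6-dien-1-yl]-2,4-bis(methoxymethoxy)benzene | CC(C)=CCC/C(C)=C/Cc1cc(Br)c(OCOC)cc1OCOC | intermediate
7 | ethyl 2-[5-geranyl-2,4-bis(methoxymethoxy)phenyl]acetate | CC(C)=CCC/C(C)=C/Cc1cc(CC(=O)OCC)c(OCOC)cc1OCOC | intermediate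
8 | 2-[5-geranyl-2,4-bis(methoxymethoxy)phenyl]-N-methoxy-N-methylacetamide | CC(C)=CCC/C(C)=C/Cc1cc(CC(=O)N(C)OC)c(OCOC)cc1OCOC | intermediate
9 | lithium enolate of 8 | [Li+].CC(C)=CCC/C(C)=C/Cc1cc(C=C([O-])N(C)OC)c(OCOC)cc1OCOC | intermediate
10 | rac-2-[5-geranyl-2,4-bis(methoxymethoxy)phenyl]-3-hydroxy-N-methoxy-N-methylpropanamide | CC(C)=CCC/C(C)=C/Cc1cc(C(CO)C(=O)N(C)OC)c(OCOC)cc1OCOC | intermediate
11 | rac-3-(tert-butyldimethylsilyloxy)-2-[5-geranyl-2,4-bis(methoxymethoxy)phenyl]-N-methoxy-N-methylpropanamide | CC(C)=CCC/C(C)=C/Cc1cc(C(CO[Si](C)(C)C(C)(C)C)C(=O)N(C)OC)c(OCOC)cc1OCOC | intermediate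
12 | methyl 2-methylacetoacetate (methyl 2-methyl-3-oxobutanoate) | CC(=O)C(C)C(=O)OC | starting material
13 | dilithium dianion (bis-enolate) of 12 | [Li+].[Li+].C=C([O-])C(C)=C([O-])OC | intermediate
14 | methyl 2-methyl-3,5-dioxohexanoate | CC(=O)CC(=O)C(C)C(=O)OC | intermediate
15 | trilithium trianion (tris-enolate) of 14 | [Li+].[Li+].[Li+].C=C([O-])C=C([O-])C(C)=C([O-])OC | intermediate
16 | rac-methyl 9-(tert-butyldimethylsilyloxy)-8-[5-geranyl-2,4-bis(methoxymethoxy)phenyl]-2-methyl-3,5,7-trioxononanoate | CC(C)=CCC/C(C)=C/Cc1cc(C(CO[Si](C)(C)C(C)(C)C)C(=O)CC(=O)CC(=O)C(C)C(=O)OC)c(OCOC)cc1OCOC | intermediate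
17 | rac-methyl 8-[5-geranyl-2,4-bis(methoxymethoxy)phenyl]-9-hydroxy-2-methyl-3,5,7-trioxononanoate | CC(C)=CCC/C(C)=C/Cc1cc(C(CO)C(=O)CC(=O)CC(=O)C(C)C(=O)OC)c(OCOC)cc1OCOC | intermediate
18 | rac-methyl 4-{5-[5-geranyl-2,4-bis(methoxymethoxy)phenyl]-4-oxo-5,6-dihydro-4H-pyran-2-yl}-2-methyl-3-oxobutanoate | CC(C)=CCC/C(C)=C/Cc1cc(C2COC(CC(=O)C(C)C(=O)OC)=CC2=O)c(OCOC)cc1OCOC | intermediate
19 | rac-3-[5-geranyl-2,4-bis(methoxymethoxy)phenyl]-5,7-dihydroxy-6-methylchroman-4-one | CC(C)=CCC/C(C)=C/Cc1cc(C2COc3cc(O)c(C)c(O)c3C2=O)c(OCOC)cc1OCOC | intermediate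
20 | rac-3-(5-geranyl-2,4-dihydroxyphenyl)-5,7-dihydroxy-6-methylchroman-4-one | CC(C)=CCC/C(C)=C/Cc1cc(C2COc3cc(O)c(C)c(O)c3C2=O)c(O)cc1O | intermediate
21 | rac-5,7-bis(tert-butyldimethylsilyloxy)-3-[2,4-bis(tert-butyldimethylsilyloxy)-5-geranylphenyl]-6-methylchroman-4-one | CC(C)=CCC/C(C)=C/Cc1cc(C2COc3cc(O[Si](C)(C)C(C)(C)C)c(C)c(O[Si](C)(C)C(C)(C)C)c3C2=O)c(O[Si](C)(C)C(C)(C)C)cc1O[Si](C)(C)C(C)(C)C | intermediate
22 | 5,7-bis(tert-butyldimethylsilyloxy)-3-[2,4-bis(tert-butyldimethylsilyloxy)-5-geranylphenyl]-6-methyl-4-(trimethylsilyloxy)-2H-chromene | CC(C)=CCC/C(C)=C/Cc1cc(C2=C(O[Si](C)(C)C)c3c(O[Si](C)(C)C(C)(C)C)c(C)c(O[Si](C)(C)C(C)(C)C)cc3OC2)c(O[Si](C)(C)C(C)(C)C)cc1O[Si](C)(C)C(C)(C)C | intermediate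
23 | (3R)-5,7-bis(tert-butyldimethylsilyloxy)-3-[2,4-bis(tert-butyldimethylsilyloxy)-5-geranylphenyl]-6-methylchroman-4-one | CC(C)=CCC/C(C)=C/Cc1cc([C@@H]2COc3cc(O[Si](C)(C)C(C)(C)C)c(C)c(O[Si](C)(C)C(C)(C)C)c3C2=O)c(O[Si](C)(C)C(C)(C)C)cc1O[Si](C)(C)C(C)(C)C | intermediate
24 | (3R)-3-{5-[(2E)-3,7-dimethylocta-2,6-dien-1-yl]-2,4-dihydroxyphenyl}-5,7-dihydroxy-6-methylchroman-4-one (CNP0348256.1) | CC(C)=CCC/C(C)=C/Cc1cc([C@@H]2COc3cc(O)c(C)c(O)c3C2=O)c(O)cc1O | target

## Step count and least certain steps

Total: 15 steps. Longest linear sequence: 14 steps (1 to 24 through steps 1 to 6 and 8 to 15); the ring A chain branch adds step 7.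

**Step 10 (key step).** It is the only step without direct precedent.
- What may go wrong in the acid stage: water may be lost across C2–C3 of the beta-hydroxy ketone, or an enol oxygen may attack in place of the hydroxyl.
- What may go wrong in the base stage: methoxide may cleave the polycarbonyl chain by retro-Claisen reaction, ring C may open reversibly by beta-elimination, or the stabilised dienolate may fail to attack the ester.
- Fallback (order of ring closures inverted, known chemistry only): from 16, the Mg(OMe)2-mediated Claisen cyclisation of the triketo ester would give the acylphloroglucinol rac-3-(tert-butyldimethylsilyloxy)-2-[5-geranyl-2,4-bis(methoxymethoxy)phenyl]-1-(2,4,6-trihydroxy-3-methylphenyl)propan-1-one F1. HF·pyridine would free the primary alcohol rac-2-[5-geranyl-2,4-bis(methoxymethoxy)phenyl]-3-hydroxy-1-(2,4,6-trihydroxy-3-methylphenyl)propan-1-one F2. A Mitsunobu etherification (PPh3, DIAD, THF) would close ring C and rejoin the route at 19.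
- Cost of the fallback: the ring A pattern is no longer fixed by construction. Closure through the more hindered, chelated hydroxyl next to the methyl group has to be expected as a minor pathway and the product purified accordingly.

**Step 8.**
- What may go wrong: the strongly basic trianion may take the acidic alpha-proton of 11 instead of adding to the carbonyl, followed by loss of silyloxide and return of 14.
- Fallback: from 11, i-Bu2AlH (THF, −78 °C) would give the aldehyde rac-3-(tert-butyldimethylsilyloxy)-2-[5-geranyl-2,4-bis(methoxymethoxy)phenyl]propanal F3. Aldehydes add polyanions faster than they are deprotonated, so aldol addition of 15 at −78 °C should give rac-methyl 9-(tert-butyldimethylsilyloxy)-8-[5-geranyl-2,4-bis(methoxymethoxy)phenyl]-7-hydroxy-2-methyl-3,5-dioxononanoate F4. Oxidation of the carbinol with Dess–Martin periodinane returns to 16.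

**Step 14.**
- What may go wrong: facial discrimination may be poor or protonation slow, because the enol silane is tetrasubstituted and flanked by the C5 silyloxy group and an ortho-silyloxy aryl ring; uncatalysed protonation by phenol would erode selectivity further.
- Fallback: from 21, asymmetric transfer hydrogenation under dynamic kinetic resolution (RuCl(p-cymene)[(R,R)-TsDPEN] or its antipode, HCO2H/Et3N) would reduce the racemising ketone to the cis alcohol (3R,4R)-5,7-bis(tert-butyldimethylsilyloxy)-3-[2,4-bis(tert-butyldimethylsilyloxy)-5-geranylphenyl]-6-methylchroman-4-ol F5. Oxidation with Dess–Martin periodinane buffered by NaHCO3 returns to 23.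

**Step 11.**
- What may go wrong: the geranyl alkene may cyclise onto the C4' hydroxyl under acid, and methoxymethyl cations may be captured by the nucleophilic C8 of ring A.
- Fallback: from 19, the ring A phenols are silylated first (TBSOTf, 2,6-lutidine) to rac-5,7-bis(tert-butyldimethylsilyloxy)-3-[5-geranyl-2,4-bis(methoxymethoxy)phenyl]-6-methylchroman-4-one F6. The MOM ethers are then removed briefly with ZnBr2 and n-PrSH (CH2Cl2, 0 °C), the thiol trapping the cation, to give rac-5,7-bis(tert-butyldimethylsilyloxy)-3-(5-geranyl-2,4-dihydroxyphenyl)-6-methylchroman-4-one F7. Silylation of the two ring B phenols (TBSOTf, 2,6-lutidine) rejoins the route at 21.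

## Further compounds

F1 | step 10 | rac-3-(tert-butyldimethylsilyloxy)-2-[5-geranyl-2,4-bis(methoxymethoxy)phenyl]-1-(2,4,6-trihydroxy-3-methylphenyl)propan-1-one | CC(C)=CCC/C(C)=C/Cc1cc(C(CO[Si](C)(C)C(C)(C)C)C(=O)c2c(O)cc(O)c(C)c2O)c(OCOC)cc1OCOC
F2 | step 10 | rac-2-[5-geranyl-2,4-bis(methoxymethoxy)phenyl]-3-hydroxy-1-(2,4,6-trihydroxy-3-methylphenyl)propan-1-one | CC(C)=CCC/C(C)=C/Cc1cc(C(CO)C(=O)c2c(O)cc(O)c(C)c2O)c(OCOC)cc1OCOC
F3 | step 8 | rac-3-(tert-butyldimethylsilyloxy)-2-[5-geranyl-2,4-bis(methoxymethoxy)phenyl]propanal | CC(C)=CCC/C(C)=C/Cc1cc(C(CO[Si](C)(C)C(C)(C)C)C=O)c(OCOC)cc1OCOC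
F4 | step 8 | rac-methyl 9-(tert-butyldimethylsilyloxy)-8-[5-geranyl-2,4-bis(methoxymethoxy)phenyl]-7-hydroxy-2-methyl-3,5-dioxononanoate | CC(C)=CCC/C(C)=C/Cc1cc(C(CO[Si](C)(C)C(C)(C)C)C(O)CC(=O)CC(=O)C(C)C(=O)OC)c(OCOC)cc1OCOC
F5 | step 14 | (3R,4R)-5,7-bis(tert-butyldimethylsilyloxy)-3-[2,4-bis(tert-butyldimethylsilyloxy)-5-geranylphenyl]-6-methylchroman-4-ol | CC(C)=CCC/C(C)=C/Cc1cc([C@@H]2COc3cc(O[Si](C)(C)C(C)(C)C)c(C)c(O[Si](C)(C)C(C)(C)C)c3[C@@H]2O)c(O[Si](C)(C)C(C)(C)C)cc1O[Si](C)(C)C(C)(C)C
F6 | step 11 | rac-5,7-bis(tert-butyldimethylsilyloxy)-3-[5-geranyl-2,4-bis(methoxymethoxy)phenyl]-6-methylchroman-4-one | CC(C)=CCC/C(C)=C/Cc1cc(C2COc3cc(O[Si](C)(C)C(C)(C)C)c(C)c(O[Si](C)(C)C(C)(C)C)c3C2=O)c(OCOC)cc1OCOC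
F7 | step 11 | rac-5,7-bis(tert-butyldimethylsilyloxy)-3-(5-geranyl-2,4-dihydroxyphenyl)-6-methylchroman-4-one | CC(C)=CCC/C(C)=C/Cc1cc(C2COc3cc(O[Si](C)(C)C(C)(C)C)c(C)c(O[Si](C)(C)C(C)(C)C)c3C2=O)c(O)cc1O
A1 | alternative 1 | 3-[5-bromo-2,4-bis(methoxymethoxy)phenyl]-5,7-bis(methoxymethoxy)-6-methyl-2H-chromene | COCOc1cc(OCOC)c(Br)cc1C1=Cc2c(OCOC)c(C)c(OCOC)cc2OC1
A2 | alternative 1 | 3,5-bis(methoxymethoxy)-4-methylphenol | COCOc1cc(O)cc(OCOC)c1C
A3 | alternative 1 | 2-[5-bromo-2,4-bis(methoxymethoxy)phenyl]prop-2-enal | COCOc1cc(OCOC)c(Br)cc1C(=C)C=O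
A4 | alternative 2 | (3R)-5,7-bis(tert-butyldimethylsilyloxy)-3-[2,4-bis(tert-butyldimethylsilyloxy)-5-geranylphenyl]-6-methylchroman-4-one | CC(C)=CCC/C(C)=C/Cc1cc([C@@H]2COc3cc(O[Si](C)(C)C(C)(C)C)c(C)c(O[Si](C)(C)C(C)(C)C)c3C2=O)c(O[Si](C)(C)C(C)(C)C)cc1O[Si](C)(C)C(C)(C)C
A5 | alternative 2 | 2-diazo-1-[2,4-bis(tert-butyldimethylsilyloxy)-6-methoxy-3-methylphenyl]-2-[2,4-bis(tert-butyldimethylsilyloxy)-5-geranylphenyl]ethanone | CC(C)=CCC/C(C)=C/Cc1cc(C(=[N+]=[N-])C(=O)c2c(OC)cc(O[Si](C)(C)C(C)(C)C)c(C)c2O[Si](C)(C)C(C)(C)C)c(O[Si](C)(C)C(C)(C)C)cc1O[Si](C)(C)C(C)(C)C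
A6 | alternative 3 | (3R,4S)-3-[5-geranyl-2,4-bis(methoxymethoxy)phenyl]-5,7-bis(methoxymethoxy)-6-methylchroman-4-ol | CC(C)=CCC/C(C)=C/Cc1cc([C@@H]2COc3cc(OCOC)c(C)c(OCOC)c3[C@H]2O)c(OCOC)cc1OCOC
A7 | alternative 3 | (1S,2R)-1-[6-bromo-2,4-bis(methoxymethoxy)-3-methylphenyl]-2-[5-geranyl-2,4-bis(methoxymethoxy)phenyl]propane-1,3-diol | CC(C)=CCC/C(C)=C/Cc1cc([C@H](CO)[C@H](O)c2c(Br)cc(OCOC)c(C)c2OCOC)c(OCOC)cc1OCOC
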